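**Assumptions**
- Positions are given in guaiane numbering (five-membered ring C1–C5; seven-membered ring C1, C5–C10; 4-Me, 10-Me, 7-i-Pr). The target read from the SMILES is (4S,5S,6R,7S,8S).
- Numbered coupling partners stand on the Reactants line; "Reagents that add atoms" holds unnumbered reagents only. Aldehyde 16 is taken as a catalogue compound.

**Retrosynthetic overview**
1. 18 ⇐ 15: Evans–Tishchenko reaction with 16 puts the aryl ester on O8 and sets C6; then desilylation.
2. 15 ⇐ 14: reductive SN1′ opening of the C1–O bond of the oxa-bridge places the alkene at C1=C10 and frees 8-OH.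
3. 14 ⇐ 12: intramolecular (4+3) cycloaddition of the epoxy enolsilane with the tethered 3-methylfuran; cyclopentane, cycloheptenone and oxa-bridge close together, and C1, C5, C7, C8 follow from the epoxide.
4. 12 ⇐ 8 (Sharpless epoxidation, i-Bu addition, oxidation); 8 ⇐ 1 + 2 via ynoate 6 and Z-selective methylcupration.
5. Ring order: furan (bought) → oxirane → five- and seven-membered carbocycles plus oxa-bridge in one step → bridge opened.

**Route**

Step 1
Reactants: 1 3-methylfuran; 2 but-3-en-2-one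
Product: 3 4-(3-methylfuran-2-yl)butan-2-one
Conditions: 1 (3 equiv), BF3·OEt2 (5 mol %), EtOH (cat.), MeNO2, −20 °C
Reagents that add atoms: none
Why: Acid-catalysed Friedel–Crafts-type Michael alkylation of the furan; the 3-methyl group makes C2 the most nucleophilic α-position and excess furan suppresses 2,5-dialkylation; no stereocentre.

Step 2
Reactants: 3 4-(3-methylfuran-2-yl)butan-2-one
Product: 6 methyl 5-(3-methylfuran-2-yl)pent-2-ynoate, via enol phosphate 4 (not isolated), via lithium acetylide 5 (not isolated)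
Conditions: LDA, THF, −78 °C; ClP(O)(OEt)2; LDA (2.3 equiv), −78 → 0 °C; ClCO2Me, −78 °C
Reagents that add atoms: methyl chloroformate COC(=O)Cl
Why: Negishi alkyne synthesis (kinetic methyl-side enolate → enol phosphate → β-elimination) leaves the terminal alkyne as its acetylide, which is C-acylated in the same flask; no stereocentre.

Step 3
Reactants: 6 methyl 5-(3-methylfuran-2-yl)pent-2-ynoate
Product: 7 methyl (2Z)-3-methyl-5-(3-methylfuran-2-yl)pent-2-enoate
Conditions: Me2CuLi, THF, −78 °C; MeOH, −78 °C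
Reagents that add atoms: lithium dimethylcuprate [Li+].C[Cu-]C
Why: syn-Carbocupration of the ynoate gives a configurationally stable alkenylcuprate that is protonated cold, so the chain and the ester end cis (Z, nerol-type geometry), which later fixes the C4/C5 relationship.

Step 4
Reactants: 7 methyl (2Z)-3-methyl-5-(3-methylfuran-2-yl)pent-2-enoate
Product: 8 (2Z)-3-methyl-5-(3-methylfuran-2-yl)pent-2-en-1-ol
Conditions: DIBAL-H (2.2 equiv), CH2Cl2, −78 °C; Rochelle salt
Reagents that add atoms: none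
Why: 1,2-Reduction of the enoate by DIBAL-H to the allylic alcohol with retention of the Z geometry.

Step 5
Reactants: 8 (2Z)-3-methyl-5-(3-methylfuran-2-yl)pent-2-en-1-ol
Product: 9 [(2R,3S)-3-methyl-3-[2-(3-methylfuran-2-yl)ethyl]oxiran-2-yl]methanol
Conditions: Ti(OiPr)4 (10 mol %), D-(−)-DET (12 mol %), t-BuOOH, 4 Å MS, CH2Cl2, −20 °C
Reagents that add atoms: tert-butyl hydroperoxide CC(C)(C)OO
Why: Sharpless asymmetric epoxidation; the D-(−)-tartrate catalyst delivers oxygen to one face of the Z-allylic alcohol (same sense as nerol → (2R,3S)-epoxynerol), setting C4 (final) and C5 (inverted later).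

Step 6
Reactants: 9 [(2R,3S)-3-methyl-3-[2-(3-methylfuran-2-yl)ethyl]oxiran-2-yl]methanol
Product: 11 3-methyl-1-[(2R,3S)-3-methyl-3-[2-(3-methylfuran-2-yl)ethyl]oxiran-2-yl]butan-1-ol (carbinol epimers), via epoxy aldehyde 10 (not isolated)
Conditions: (COCl)2, DMSO, CH2Cl2, −78 °C; Et3N; then i-BuMgBr (5 equiv), THF, −78 → 0 °C
Reagents that add atoms: isobutylmagnesium bromide CC(C)C[Mg]Br
Why: Swern oxidation followed by Grignard addition in the same flask avoids handling the epoxy aldehyde; the new carbinol centre is oxidised in the next step, so its configuration does not matter.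

Step 7
Reactants: 11 3-methyl-1-[(2R,3S)-3-methyl-3-[2-(3-methylfuran-2-yl)ethyl]oxiran-2-yl]butan-1-ol
Product: 12 3-methyl-1-[(2S,3S)-3-methyl-3-[2-(3-methylfuran-2-yl)ethyl]oxiran-2-yl]butan-1-one
Conditions: TPAP (5 mol %), NMO, 4 Å MS, CH2Cl2, rt
Reagents that add atoms: none
Why: Ley–Griffith oxidation under neutral conditions gives the α,β-epoxy ketone without touching the epoxide or the furan.

Step 8
Reactants: 12 3-methyl-1-[(2S,3S)-3-methyl-3-[2-(3-methylfuran-2-yl)ethyl]oxiran-2-yl]butan-1-one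
Product: 14 (1S,4S,5R,7R,8S)-4,10-dimethyl-7-(propan-2-yl)-4-[(triethylsilyl)oxy]-11-oxatricyclo[6.2.1.0(1,5)]undec-9-en-6-one, via epoxy enolsilane 13 (not isolated)
Conditions: Et3N (1.1 equiv), TESOTf (1.3 equiv), CH2Cl2, −78 → −40 °C
Reagents that add atoms: triethylsilyl trifluoromethanesulfonate CC[Si](CC)(CC)OS(=O)(=O)C(F)(F)F
Why: Soft enolisation gives the (Z)-enolsilane on the CH2 side and the excess TESOTf then silylates the epoxide, so the siloxyallyl cation is captured by furan C2 anti to the leaving oxygen (SN2-like inversion at C5) and at C7 by furan C5 through a compact transition state with the tether in the outside (W) position; this intramolecular (4+3) cycloaddition of an epoxy enolsilane closes cyclopentane, cycloheptenone and oxa-bridge at once, keeps C4, sets C1/C5/C8 with H5 cis to the bridge, and leaves the enolisable C7 with i-Pr equatorial.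

Step 9
Reactants: 14 (1S,4S,5R,7R,8S)-4,10-dimethyl-7-(propan-2-yl)-4-[(triethylsilyl)oxy]-11-oxatricyclo[6.2.1.0(1,5)]undec-9-en-6-one
Product: 15 (3S,3aR,5R,6S)-6-hydroxy-3,8-dimethyl-5-(propan-2-yl)-3-[(triethylsilyl)oxy]-2,3,3a,5,6,7-hexahydroazulen-4(1H)-one
Conditions: Et3SiH (5 equiv), BF3·OEt2 (1.5 equiv), CH2Cl2, −78 °C; H2O (pH 7 buffer)
Reagents that add atoms: none
Why: Proposed new method: BF3 binds the bridging oxygen and the tertiary allylic C1–O bond ionises in preference to the secondary C8–O bond (tertiary centre, strain relief at the quaternary bridgehead), giving the C1–C10–C9 allyl cation that Et3SiH reduces at the less hindered terminus C9, so the tetrasubstituted C1=C10 alkene forms and O8 is released with C8 untouched; the closest known reaction type is Kursanov–Parnes ionic hydrogenation of tertiary allylic ethers.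

Step 10
Reactants: 15 (3S,3aR,5R,6S)-6-hydroxy-3,8-dimethyl-5-(propan-2-yl)-3-[(triethylsilyl)oxy]-2,3,3a,5,6,7-hexahydroazulen-4(1H)-one; 16 4-[(tert-butyldimethylsilyl)oxy]-3-methoxybenzaldehyde
Product: 17 (3S,3aS,4R,5S,6S)-4-hydroxy-3,8-dimethyl-5-(propan-2-yl)-3-[(triethylsilyl)oxy]-1,2,3,3a,4,5,6,7-octahydroazulen-6-yl 4-[(tert-butyldimethylsilyl)oxy]-3-methoxybenzoate
Conditions: 16 (6 equiv), SmI2 (30 mol %), THF, −10 °C
Reagents that add atoms: none
Why: Evans–Tishchenko reduction: the Sm(III)-bound hemiacetal of O8 with 16 transfers hydride intramolecularly to the C6 ketone from the face of O8, giving the 1,3-anti diol monoester with the aryl ester on O8 and 6-OH trans to it (6R); the neutral conditions spare the β,γ-unsaturated ketone and the silyl ethers.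

Step 11
Reactants: 17 (3S,3aS,4R,5S,6S)-4-hydroxy-3,8-dimethyl-5-(propan-2-yl)-3-[(triethylsilyl)oxy]-1,2,3,3a,4,5,6,7-octahydroazulen-6-yl 4-[(tert-butyldimethylsilyl)oxy]-3-methoxybenzoate
Product: 18 (3S,3aS,4R,5S,6S)-3,4-dihydroxy-3,8-dimethyl-5-(propan-2-yl)-1,2,3,3a,4,5,6,7-octahydroazulen-6-yl 4-hydroxy-3-methoxybenzoate
Conditions: HF·pyridine, pyridine, THF, 0 °C → rt
Reagents that add atoms: none
Why: Fluoride cleavage of the aryl TBS ether and the tertiary TES ether under buffered, non-basic conditions avoids 1,3-acyl migration; no stereocentre is touched.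

**Compound list**

1 | 3-methylfuran | Cc1ccoc1 | starting material
2 | but-3-en-2-one (methyl vinyl ketone) | CC(=O)C=C | starting material
3 | 4-(3-methylfuran-2-yl)butan-2-one | CC(=O)CCc1occc1C | intermediate
4 | diethyl 4-(3-methylfuran-2-yl)but-1-en-2-yl phosphate | C=C(OP(=O)(OCC)OCC)CCc1occc1C | intermediate
5 | lithium 4-(3-methylfuran-2-yl)but-1-yn-1-ide | [Li]C#CCCc1occc1C | intermediate
6 | methyl 5-(3-methylfuran-2-yl)pent-2-ynoate | COC(=O)C#CCCc1occc1C | intermediate
7 | methyl (2Z)-3-methyl-5-(3-methylfuran-2-yl)pent-2-enoate | COC(=O)/C=C(/C)CCc1occc1C | intermediate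
8 | (2Z)-3-methyl-5-(3-methylfuran-2-yl)pent-2-en-1-ol | OC/C=C(/C)CCc1occc1C | intermediate
9 | [(2R,3S)-3-methyl-3-[2-(3-methylfuran-2-yl)ethyl]oxiran-2-yl]methanol | OC[C@H]1O[C@@]1(C)CCc1occc1C | intermediate
10 | (2S,3S)-3-methyl-3-[2-(3-methylfuran-2-yl)ethyl]oxirane-2-carbaldehyde | O=C[C@H]1O[C@@]1(C)CCc1occc1C | intermediate
11 | 3-methyl-1-[(2R,3S)-3-methyl-3-[2-(3-methylfuran-2-yl)ethyl]oxiran-2-yl]butan-1-ol (carbinol epimers) | CC(C)CC(O)[C@H]1O[C@@]1(C)CCc1occc1C | intermediate
12 | 3-methyl-1-[(2S,3S)-3-methyl-3-[2-(3-methylfuran-2-yl)ethyl]oxiran-2-yl]butan-1-one | CC(C)CC(=O)[C@H]1O[C@@]1(C)CCc1occc1C | intermediate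
13 | triethyl({(1Z)-3-methyl-1-[(2S,3S)-3-methyl-3-[2-(3-methylfuran-2-yl)ethyl]oxiran-2-yl]but-1-en-1-yl}oxy)silane | CC(C)/C=C(\O[Si](CC)(CC)CC)[C@H]1O[C@@]1(C)CCc1occc1C | intermediate
14 | (1S,4S,5R,7R,8S)-4,10-dimethyl-7-(propan-2-yl)-4-[(triethylsilyl)oxy]-11-oxatricyclo[6.2.1.0(1,5)]undec-9-en-6-one | O1[C@H]2C=C(C)[C@@]13CC[C@](C)(O[Si](CC)(CC)CC)[C@@H]3C(=O)[C@@H]2C(C)C | intermediate
15 | (3S,3aR,5R,6S)-6-hydroxy-3,8-dimethyl-5-(propan-2-yl)-3-[(triethylsilyl)oxy]-2,3,3a,5,6,7-hexahydroazulen-4(1H)-one | O[C@H]1CC(C)=C2CC[C@](C)(O[Si](CC)(CC)CC)[C@@H]2C(=O)[C@@H]1C(C)C | intermediate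
16 | 4-[(tert-butyldimethylsilyl)oxy]-3-methoxybenzaldehyde | COc1cc(C=O)ccc1O[Si](C)(C)C(C)(C)C | starting material
17 | (3S,3aS,4R,5S,6S)-4-hydroxy-3,8-dimethyl-5-(propan-2-yl)-3-[(triethylsilyl)oxy]-1,2,3,3a,4,5,6,7-octahydroazulen-6-yl 4-[(tert-butyldimethylsilyl)oxy]-3-methoxybenzoate | COc1cc(C(=O)O[C@H]2CC(C)=C3CC[C@](C)(O[Si](CC)(CC)CC)[C@@H]3[C@H](O)[C@@H]2C(C)C)ccc1O[Si](C)(C)C(C)(C)C | intermediate
18 | (3S,3aS,4R,5S,6S)-3,4-dihydroxy-3,8-dimethyl-5-(propan-2-yl)-1,2,3,3a,4,5,6,7-octahydroazulen-6-yl 4-hydroxy-3-methoxybenzoate (CNP0299353.1) | COc1cc(C(=O)O[C@H]2CC(C)=C3CC[C@](C)(O)[C@@H]3[C@H](O)[C@@H]2C(C)C)ccc1O | target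

**Totals and risks**

Total step count: 11. Longest linear sequence: 11 steps (1 → 18); aldehyde 16 enters in step 10.

Most likely to fail, step 8. The epoxy enolsilane may react through a transition state that puts the oxa-bridge trans to H5, or the one-flask enolisation and cycloaddition may not tolerate the ammonium triflate. The fallback sets out from 12 and comes back at 14. The epoxide is opened at the α-carbon with MgBr2·OEt2 (chelation-controlled SN2) to the bromohydrin (5R,6S)-5-bromo-6-hydroxy-2,6-dimethyl-8-(3-methylfuran-2-yl)octan-4-one F1, which is silylated (TESOTf, 2,6-lutidine) to the triethylsilyl ether (5R,6S)-5-bromo-2,6-dimethyl-8-(3-methylfuran-2-yl)-6-[(triethylsilyl)oxy]octan-4-one F2. F2 is then dehydrobrominated under Föhlisch conditions (Et3N, CF3CH2OH, rt) to a free oxyallyl cation that adds to the furan to give 14. This replaces Lewis-acid epoxide activation by base-mediated oxyallyl generation in an ionising protic solvent, so the ring fusion is governed by the tether and not by SN2 inversion.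

Step 9. The wrong bridge bond (C8–O) may ionise, or the β,γ-unsaturated ketone may slip into conjugation. The fallback sets out from 14 and comes back at 15. A hydrogen-atom-transfer Markovnikov hydrobromination (Co(acac)2, t-BuOOH, Et3SiH, TsBr) adds H to C9 and Br to C10, giving the tertiary bromide (1S,4S,5R,7R,8S)-10-bromo-4,10-dimethyl-7-(propan-2-yl)-4-[(triethylsilyl)oxy]-11-oxatricyclo[6.2.1.0(1,5)]undecan-6-one F3. Zinc dust in ethanol then effects a Boord-type reductive β-elimination; only the C1–O bond is β to C10, so the C1=C10 alkene and free 8-OH of 15 result. This is a radical/organometallic sequence in which the position of the halogen, not cation stability, fixes the regiochemistry.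

Step 10. The electron-rich aldehyde 16 may be a sluggish Tishchenko partner, or the acyl group may migrate to O6. The fallback sets out from 15 and comes back at 17. Evans–Saksena reduction (Me4NBH(OAc)3, MeCN/AcOH, −30 °C) gives the anti-diol (3S,3aS,4R,5R,6S)-3,8-dimethyl-5-(propan-2-yl)-3-[(triethylsilyl)oxy]-1,2,3,3a,4,5,6,7-octahydroazulene-4,6-diol F4. Pinnick oxidation of 16 gives 4-[(tert-butyldimethylsilyl)oxy]-3-methoxybenzoic acid F5, which is coupled under Yamaguchi conditions to the less hindered 8-OH of F4 to give 17. This separates the reduction (external, hydroxyl-directed hydride) from the acylation.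

**Further compounds**

F1 | step 8 | (5R,6S)-5-bromo-6-hydroxy-2,6-dimethyl-8-(3-methylfuran-2-yl)octan-4-one | CC(C)CC(=O)[C@H](Br)[C@@](C)(O)CCc1occc1C
F2 | step 8 | (5R,6S)-5-bromo-2,6-dimethyl-8-(3-methylfuran-2-yl)-6-[(triethylsilyl)oxy]octan-4-one | CC(C)CC(=O)[C@H](Br)[C@@](C)(O[Si](CC)(CC)CC)CCc1occc1C
F3 | step 9 | (1S,4S,5R,7R,8S)-10-bromo-4,10-dimethyl-7-(propan-2-yl)-4-[(triethylsilyl)oxy]-11-oxatricyclo[6.2.1.0(1,5)]undecan-6-one (C10 epimers) | O1[C@H]2CC(C)(Br)[C@@]13CC[C@](C)(O[Si](CC)(CC)CC)[C@@H]3C(=O)[C@@H]2C(C)C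
F4 | step 10 | (3S,3aS,4R,5R,6S)-3,8-dimethyl-5-(propan-2-yl)-3-[(triethylsilyl)oxy]-1,2,3,3a,4,5,6,7-octahydroazulene-4,6-diol | O[C@H]1CC(C)=C2CC[C@](C)(O[Si](CC)(CC)CC)[C@@H]2[C@H](O)[C@@H]1C(C)C
F5 | step 10 | 4-[(tert-butyldimethylsilyl)oxy]-3-methoxybenzoic acid | COc1cc(C(=O)O)ccc1O[Si](C)(C)C(C)(C)C
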